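I wanted the target from this flask, but the target came slowly, standing at 9.5% in Friday's run and 7.8% in Wednesday's after 12.0 min, so I first asked how much of the charge would still be starting material after 20 min at 0.033 M.

| flask | starting material | remark | time |
|---|---|---|---|
| Friday's | 0.022 M | run made earlier |  |
| Wednesday's | 0.050 M | run made earlier |  |
| flask | 0.033 M |  | 20 min |

| run | time / min | other conformer / % | target / % | isomer of the product / % | starting material / % |
|---|---|---|---|---|---|
| Friday's | 1.00 | 1.1 | 1.5 | 1.6 | 96.4 |
| Friday's | 2.00 | 4.4 | 0.7 | 0.5 | 93.7 |
| Friday's | 3.00 | 7.5 | 2.6 | 0 | 92.8 |
| Friday's | 6.00 | 8.6 | 6.0 | 0.2 | 86.1 |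
| Friday's | 12.0 | 11.5 | 9.5 | 2.6 | 75.2 |
| Wednesday's | 1.00 | 1.3 | 1.9 | 0 | 97.5 |
| Wednesday's | 2.00 | 3.0 | 0.5 | 0 | 94.0 |
| Wednesday's | 3.00 | 4.5 | 3.1 | 0.3 | 91.5 |
| Wednesday's | 6.00 | 9.3 | 5.9 | 0.5 | 85.2 |
| Wednesday's | 12.0 | 11.3 | 7.8 | 0.7 | 72.7 |

(scatter of a reading: 1 percentage point)

- a reading or a percentage of target counts all its forms, free or not

- the species that holds most of what was charged as starting material, at 20 min (starting material / other conformer / target / isomer of the product)
- the largest share itself, whichever of these holds it, in percent of the starting material charged

I read the two runs as a ladder, from the change that eased soonest to the one that showed latest. The other conformer came first: at 6.00 min it stood at 8.6% on Friday and 9.3% on Wednesday, and by 12.0 min it had added less than that , reaching 11.5% and 11.3%. Next came the fall of starting material, the large change, in which I treated the charge as a small correction, because a factor of 2.27 in charge moved the reading at 12.0 min by 2.5 percentage points, less than the 25 points that Friday's run had lost by then, with a scatter of 1 point per reading, and this flask's 0.033 M lies between the two charges. The isomer of the product came last, reading 2.6% on Friday and 0.7% on Wednesday at 12.0 min, less than the target in each of these two readings .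

From the mean of the two last readings I got 0.0251 /min for the loss constant, the apparent first-order rate constant, by which I mean the logarithm of one over the fraction of the charge left, divided by the time. Its time scale of 39.8 min is longer than the 20 min asked, and my reckoning left 60.5% of the charge as starting material, which is more than whatever had left it, wherever that went.

The forecast put starting material first at 61%, a little more than my figure, on the ground that “Its loss is therefore close to first order”.

The flask gave starting material at 61.7%, which is 1.2 points above my reckoning. Moving the charge from Friday's run to this flask, with the time held at Friday's last reading, gives 73.5% of starting material against 73.7% for Friday's run without its scatter. The loss constant put to use at 10.0 min in this flask gives 77.8%, and the flask holds 77.0% then.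

    starting material ⇌ other conformer (K = 0.450, k = 0.0200 /min)
    starting material ⇌ target (K = 5.90, k = 0.00980 /min)
    other conformer → isomer of the product (k = 0.0180 /min)
    crystals ⇌ target, rate k4*(cs4 - [target]) while solid is left; crystals form when [target] > cs4 (solubility = 25.0 mM, k = 0.240 /min)
    2 other conformer → self-condensation product (k = 7.00 /M/min)

For the neighbouring flask read at 30 min, the loss constant gives 47.1% of the charge as starting material. The computed flask holds 50.2%, which is 3.2 points more.

All runs are simulated with constants of no real substance; scatter was added.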